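The route cuts the bond between quaternary ring carbon C6 and pyrone carbon C6′. Ring atoms C1–C6 with methyls on C2, C4 and C6 are the skeleton of 2,4,6-trimethylphenol. A lead(IV) ligand coupling of this phenol with a pyron-6-yllead triacetate under a chiral amine joins the pyrone to a methyl-bearing ortho carbon, dearomatises the ring and sets C6 in one operation. The product is the 2,4-dienone with the C2–C5 diene in place and C1 as a ketone. The lead reagent comes from the 6-unsubstituted pyrone by magnesiation, stannylation and tin–lead exchange. C1 is finished by alkenylcerium addition and palladium–formate hydride delivery with inversion.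

Key step: step 6

Remark (numbering): ring atoms C1–C6 are numbered as in the target (C1 carries the side chain, C6 is quaternary); pyrone atoms are primed (C6′ is bonded to C6).
Remark (assumption): the sense of induction of a chiral amine on lead cannot be predicted; the route is written for the alkaloid that gives (S)-13.
Remark (descriptors): the CIP label at C6 changes from S (13, 27) to R (28–30) with no change in space, because C1 loses its oxygen.

Step 1
Reactants: 1 methyl 2-methyl-3-oxopentanoate; 2 methyl formate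
Product: 4 methyl 2,4-dimethyl-3,5-dioxopentanoate (tautomer mixture), via dilithium dianion of methyl 2-methyl-3-oxopentanoate 3 (not isolated)
Conditions: LDA (2.1 equiv), THF, −78 → 0 °C; HCO2Me (0.5 equiv), −78 → 0 °C; aq. HCl
Reagents that add atoms: none
Why: Huckin–Weiler dianion Claisen condensation, in which the γ-carbanion (C4) of the 1,3-dianion is the more nucleophilic site and is formylated; both α-carbons are enolised in the next step, so no stereocentre matters.

Step 2
Reactants: 4 methyl 2,4-dimethyl-3,5-dioxopentanoate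
Product: 5 4-hydroxy-3,5-dimethyl-2H-pyran-2-one
Conditions: DBU, toluene, 60 °C; aq. HCl
Reagents that add atoms: none
Why: base-mediated lactonisation of a 3,5-dioxo ester, the enol oxygen of the formyl group attacking the ester with loss of methanol to give the 4-hydroxy-2-pyranone.

Step 3
Reactants: 5 4-hydroxy-3,5-dimethyl-2H-pyran-2-one
Product: 7 2-methoxy-3,5-dimethyl-4H-pyran-4-one, via 4-hydroxy-2-methoxy-3,5-dimethylpyrylium triflate 6 (not isolated)
Conditions: MeOTf, CH2Cl2, rt; aq. NaHCO3
Reagents that add atoms: methyl trifluoromethanesulfonate, COS(=O)(=O)C(F)(F)F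
Why: hard O-methylation of the neutral hydroxypyranone at the lactone carbonyl oxygen followed by loss of the 4-OH proton, the known regioselective route to α-methoxy-γ-pyrones (the 4-methoxy-2-pyranone isomer is the expected minor by-product).

Step 4
Reactants: 7 2-methoxy-3,5-dimethyl-4H-pyran-4-one
Product: 9 2-methoxy-3,5-dimethyl-6-(tributylstannyl)-4H-pyran-4-one, via chloro(6-methoxy-3,5-dimethyl-4-oxo-4H-pyran-2-yl)magnesium 8 (not isolated)
Conditions: TMPMgCl·LiCl (1.2 equiv), THF, −40 °C; Bu3SnCl, −40 °C → rt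
Reagents that add atoms: tributyltin chloride, CCCC[Sn](Cl)(CCCC)CCCC
Why: directed deprotonative magnesiation with a hindered TMP-amide base at the only ring C–H, which is acidified by the adjacent ring oxygen as in the C2-metalation of chromones and 4-pyranones (C3′/C5′ are blocked by methyl), followed by stannyl chloride quench.

Step 5
Reactants: 9 2-methoxy-3,5-dimethyl-6-(tributylstannyl)-4H-pyran-4-one
Product: 10 (6-methoxy-3,5-dimethyl-4-oxo-4H-pyran-2-yl)lead triacetate
Conditions: Pb(OAc)4 (1.05 equiv), Hg(OAc)2 (5 mol%), CHCl3, rt → 40 °C, dark; hexane trituration, used at once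
Reagents that add atoms: lead tetraacetate, CC(=O)O[Pb](OC(C)=O)(OC(C)=O)OC(C)=O
Why: tin–lead exchange, a mercury(II)-catalysed ipso-plumbyldestannylation of an sp2 C–Sn bond as used for aryl, heteroaryl and alkenyl stannanes; the pyronyl carbon has no β-hydrogen, so the elimination paths of simple alkenyllead triacetates are closed.

Step 6
Reactants: 10 (6-methoxy-3,5-dimethyl-4-oxo-4H-pyran-2-yl)lead triacetate; 11 2,4,6-trimethylphenol
Product: 13 (6S)-6-(6-methoxy-3,5-dimethyl-4-oxo-4H-pyran-2-yl)-2,4,6-trimethylcyclohexa-2,4-dien-1-one, via diacetato(6-methoxy-3,5-dimethyl-4-oxo-4H-pyran-2-yl)(2,4,6-trimethylphenoxy)lead 12 (not isolated)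
Conditions: chiral alkaloid (3 equiv; a sparteine enantiomer or brucine, the one that gives (S)-13 being chosen by trial), 4 Å MS, toluene, −40 → 0 °C, dark
Reagents that add atoms: none
Why: Proposed new method: acetate on lead(IV) of 10 is exchanged for the phenoxide of 11 to give 12 with the alkaloid on lead, and reductive ligand coupling through a cyclic O–Pb–C transition state moves the pyronyl group to the methyl-bearing ortho carbon and releases lead(II) acetate. The closest known reaction types are the pyridine-promoted ortho-arylation of 2,4,6-trimethylphenol by aryllead triacetates to 6-aryl-cyclohexa-2,4-dienones and the brucine-mediated enantioselective arylation of phenols by aryllead triacetates; a 4-pyranon-2-yl group on lead and control of a quaternary centre are the new elements, and the oxygen-bearing sp2 carbon on lead resembles the 2-furyl and alkenyl groups that do transfer. No ring closes; the C6–C6′ bond and the stereocentre C6 are formed. The two ortho carbons are homotopic (C2 axis of the phenoxide) and only their faces are enantiotopic, so the configuration of C6 is decided by the ring face on which the amine-bound lead sits, which the chiral alkaloid, not the substrate, has to control. The selectivity needed is ortho-C over para-C and O, secured because the group is delivered within the Pb–O-bound complex, and the methyl on the attacked carbon prevents rearomatisation, so the 2,4-dienone with the C2–C5 diene and all three ring methyls is kept.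

Step 7
Reactants: 14 (S)-but-3-yn-2-ol
Product: 15 (S)-but-3-yn-2-yl methanesulfonate
Conditions: MsCl, Et3N, CH2Cl2, −78 → 0 °C
Reagents that add atoms: methanesulfonyl chloride, CS(=O)(=O)Cl
Why: O-sulfonylation of a secondary alcohol, which does not touch the stereocentre.

Step 8
Reactants: 15 (S)-but-3-yn-2-yl methanesulfonate; 16 propanal
Product: 18 (3S,4R)-4-methylhex-5-yn-3-ol, via (aR)-buta-1,2-dien-1-ylzinc methanesulfonate 17 (not isolated)
Conditions: Pd(OAc)2 (5 mol%), PPh3 (5 mol%), Et2Zn (3 equiv), THF, −78 → −20 °C; aq. NH4Cl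
Reagents that add atoms: none
Why: Marshall propargylation, in which anti-SN2′ oxidative addition of Pd(0), Pd→Zn transmetalation and cyclic SE2′ addition to the aldehyde transfer the mesylate chirality to the methyl-bearing carbon (4R, net inversion) and give the anti carbinol (3S); any 3R epimer is harmless because C3 becomes the ketone.

Step 9
Reactants: 18 (3S,4R)-4-methylhex-5-yn-3-ol
Product: 19 triethyl{[(3S,4R)-4-methylhex-5-yn-3-yl]oxy}silane
Conditions: TESCl, imidazole, CH2Cl2, 0 °C → rt
Reagents that add atoms: chlorotriethylsilane, CC[Si](Cl)(CC)CC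
Why: silylation of the secondary alcohol; the TES ether should survive the organometallic steps and be cleaved under buffered fluoride at the end.

Step 10
Reactants: 19 triethyl{[(3S,4R)-4-methylhex-5-yn-3-yl]oxy}silane
Product: 21 triethyl{[(3S,4R)-4-methylhept-5-yn-3-yl]oxy}silane, via [(3R,4S)-3-methyl-4-(triethylsilyloxy)hex-1-yn-1-yl]lithium 20 (not isolated)
Conditions: n-BuLi, THF, −78 °C; MeI, DMPU, −78 °C → rt
Reagents that add atoms: iodomethane, CI
Why: deprotonation of the terminal alkyne and SN2 methylation of the lithium acetylide.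

Step 11
Reactants: 21 triethyl{[(3S,4R)-4-methylhept-5-yn-3-yl]oxy}silane
Product: 23 triethyl{[(3S,4R,5E)-6-iodo-4-methylhept-5-en-3-yl]oxy}silane, via chlorobis(cyclopentadienyl)[(2E,4R,5S)-4-methyl-5-(triethylsilyloxy)hept-2-en-2-yl]zirconium 22 (not isolated)
Conditions: Cp2Zr(H)Cl (2.5 equiv), THF, 50 °C; I2, 0 °C
Reagents that add atoms: iodine, II
Why: Schwartz hydrozirconation, a syn H–Zr addition in which excess reagent equilibrates zirconium to the less hindered methyl-bearing alkyne carbon, followed by iodinolysis with retention to the (E)-2-iodoalkene.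

Step 12
Reactants: 23 triethyl{[(3S,4R,5E)-6-iodo-4-methylhept-5-en-3-yl]oxy}silane; 13 (6S)-6-(6-methoxy-3,5-dimethyl-4-oxo-4H-pyran-2-yl)-2,4,6-trimethylcyclohexa-2,4-dien-1-one
Product: 27 (1S,6S)-6-(6-methoxy-3,5-dimethyl-4-oxo-4H-pyran-2-yl)-2,4,6-trimethyl-1-[(2E,4R,5S)-4-methyl-5-(triethylsilyloxy)hept-2-en-2-yl]cyclohexa-2,4-dien-1-yl methyl carbonate, via alkenyllithium from 23 (I replaced by Li, geometry retained) 24 (not isolated), via dichloro[(2E,4R,5S)-4-methyl-5-(triethylsilyloxy)hept-2-en-2-yl]cerium 25 (not isolated), via dichlorocerium alkoxide of the tertiary carbinol 26 (not isolated)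
Conditions: 23 (1.6 equiv), t-BuLi (3.2 equiv), Et2O, −78 °C; CeCl3, THF, −78 °C; 13, −78 °C; ClCO2Me, −78 → 0 °C; dark, taken on crude
Reagents that add atoms: methyl chloroformate, COC(=O)Cl
Why: iodine–lithium exchange with retention of alkene geometry, transmetalation to the weakly basic, oxophilic organocerium and 1,2-addition to the non-enolisable C1 ketone (the fully substituted pyrone is far less electrophilic), with C1 set by substrate control, attack anti to the larger pyrone on C6 placing oxygen cis to the pyrone; acylating the alkoxide in the same flask avoids isolating the ionisable tertiary carbinol.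

Step 13
Reactants: 27 tertiary methyl carbonate
Product: 28 triethyl{[(3S,4R,5E)-6-[(1S,6R)-6-(6-methoxy-3,5-dimethyl-4-oxo-4H-pyran-2-yl)-2,4,6-trimethylcyclohexa-2,4-dien-1-yl]-4-methylhept-5-en-3-yl]oxy}silane
Conditions: Pd2(dba)3·CHCl3 (5 mol%), n-Bu3P (20 mol%), HCO2H/Et3N, THF, rt, dark
Reagents that add atoms: none
Why: Tsuji-type palladium–formate hydrogenolysis of a tertiary allylic carbonate, in which Pd(0) ionises anti to the carbonate (from the face anti to the pyrone) and the palladium formate loses CO2 and delivers hydride from the metal side to the more substituted allyl terminus C1 (net inversion), so H ends trans and the alkenyl group cis to the pyrone while the C2–C5 diene and the (E)-alkene are restored.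

Step 14
Reactants: 28 TES ether
Product: 29 (3S,4R,5E)-6-[(1S,6R)-6-(6-methoxy-3,5-dimethyl-4-oxo-4H-pyran-2-yl)-2,4,6-trimethylcyclohexa-2,4-dien-1-yl]-4-methylhept-5-en-3-ol
Conditions: HF·pyridine, pyridine, THF, 0 °C, dark
Reagents that add atoms: none
Why: buffered fluoride cleavage of the triethylsilyl ether, which affects no stereocentre and spares the diene and the methoxypyrone.

Step 15
Reactants: 29 secondary alcohol
Product: 30 (4R,5E)-6-[(1S,6R)-6-(6-methoxy-3,5-dimethyl-4-oxo-4H-pyran-2-yl)-2,4,6-trimethylcyclohexa-2,4-dien-1-yl]-4-methylhept-5-en-3-one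
Conditions: Dess–Martin periodinane, NaHCO3, CH2Cl2, 0 °C, dark
Reagents that add atoms: none
Why: Dess–Martin oxidation under neutral, buffered conditions converts the carbinol to the ketone without epimerising the α-stereocentre C4 or moving the β,γ-alkene into conjugation.

Compound list
1 | methyl 2-methyl-3-oxopentanoate | CCC(=O)C(C)C(=O)OC | starting material
2 | methyl formate | COC=O | starting material
3 | dilithium dianion of methyl 2-methyl-3-oxopentanoate (dilithium 1-methoxy-2-methylpenta-1,3-diene-1,3-diolate) | CC=C(O[Li])C(C)=C(O[Li])OC | intermediate (not isolated)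
4 | methyl 2,4-dimethyl-3,5-dioxopentanoate (tautomer mixture) | COC(=O)C(C)C(=O)C(C)C=O | intermediate
5 | 4-hydroxy-3,5-dimethyl-2H-pyran-2-one | CC1=COC(=O)C(C)=C1O | intermediate
6 | 4-hydroxy-2-methoxy-3,5-dimethylpyrylium triflate | COc1[o+]cc(C)c(O)c1C.[O-]S(=O)(=O)C(F)(F)F | intermediate (not isolated)
7 | 2-methoxy-3,5-dimethyl-4H-pyran-4-one | COc1occ(C)c(=O)c1C | intermediate
8 | chloro(6-methoxy-3,5-dimethyl-4-oxo-4H-pyran-2-yl)magnesium | COc1oc([Mg]Cl)c(C)c(=O)c1C | intermediate (not isolated)
9 | 2-methoxy-3,5-dimethyl-6-(tributylstannyl)-4H-pyran-4-one | CCCC[Sn](CCCC)(CCCC)c1oc(OC)c(C)c(=O)c1C | intermediate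
10 | (6-methoxy-3,5-dimethyl-4-oxo-4H-pyran-2-yl)lead triacetate | COc1oc([Pb](OC(C)=O)(OC(C)=O)OC(C)=O)c(C)c(=O)c1C | intermediate
11 | 2,4,6-trimethylphenol | Cc1cc(C)c(O)c(C)c1 | starting material
12 | diacetato(6-methoxy-3,5-dimethyl-4-oxo-4H-pyran-2-yl)(2,4,6-trimethylphenoxy)lead | COc1oc([Pb](OC(C)=O)(OC(C)=O)Oc2c(C)cc(C)cc2C)c(C)c(=O)c1C | intermediate (not isolated)
13 | (6S)-6-(6-methoxy-3,5-dimethyl-4-oxo-4H-pyran-2-yl)-2,4,6-trimethylcyclohexa-2,4-dien-1-one | O=C1C(C)=CC(C)=C[C@@]1(C)c1oc(OC)c(C)c(=O)c1C | intermediate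
14 | (S)-but-3-yn-2-ol | C[C@H](O)C#C | starting material
15 | (S)-but-3-yn-2-yl methanesulfonate | C[C@H](OS(C)(=O)=O)C#C | intermediate
16 | propanal | CCC=O | starting material
17 | (aR)-buta-1,2-dien-1-ylzinc methanesulfonate | CS(=O)(=O)O[Zn]C([H])=[C@@]=C(C)[H] | intermediate (not isolated)
18 | (3S,4R)-4-methylhex-5-yn-3-ol | CC[C@H](O)[C@H](C)C#C | intermediate
19 | triethyl{[(3S,4R)-4-methylhex-5-yn-3-yl]oxy}silane | CC[C@H](O[Si](CC)(CC)CC)[C@H](C)C#C | intermediate
20 | [(3R,4S)-3-methyl-4-(triethylsilyloxy)hex-1-yn-1-yl]lithium | CC[C@H](O[Si](CC)(CC)CC)[C@H](C)C#C[Li] | intermediate (not isolated)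
21 | triethyl{[(3S,4R)-4-methylhept-5-yn-3-yl]oxy}silane | CC[C@H](O[Si](CC)(CC)CC)[C@H](C)C#CC | intermediate
22 | chlorobis(cyclopentadienyl)[(2E,4R,5S)-4-methyl-5-(triethylsilyloxy)hept-2-en-2-yl]zirconium | CC[C@H](O[Si](CC)(CC)CC)[C@H](C)/C=C(\C)[Zr](Cl)(C1C=CC=C1)C1C=CC=C1 | intermediate (not isolated)
23 | triethyl{[(3S,4R,5E)-6-iodo-4-methylhept-5-en-3-yl]oxy}silane | CC[C@H](O[Si](CC)(CC)CC)[C@H](C)/C=C(\C)I | intermediate
24 | alkenyllithium from 23: [(4R,5S)-4-methyl-5-(triethylsilyloxy)hept-2-en-2-yl]lithium, geometry of 23 retained | CC[C@H](O[Si](CC)(CC)CC)[C@H](C)/C=C(\C)[Li] | intermediate (not isolated)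
25 | dichloro[(2E,4R,5S)-4-methyl-5-(triethylsilyloxy)hept-2-en-2-yl]cerium | CC[C@H](O[Si](CC)(CC)CC)[C@H](C)/C=C(\C)[Ce](Cl)Cl | intermediate (not isolated)
26 | dichlorocerium (1S,6S)-6-(6-methoxy-3,5-dimethyl-4-oxo-4H-pyran-2-yl)-2,4,6-trimethyl-1-[(2E,4R,5S)-4-methyl-5-(triethylsilyloxy)hept-2-en-2-yl]cyclohexa-2,4-dien-1-olate | CC[C@H](O[Si](CC)(CC)CC)[C@H](C)/C=C(\C)[C@]1(O[Ce](Cl)Cl)C(C)=CC(C)=C[C@@]1(C)c1oc(OC)c(C)c(=O)c1C | intermediate (not isolated)
27 | (1S,6S)-6-(6-methoxy-3,5-dimethyl-4-oxo-4H-pyran-2-yl)-2,4,6-trimethyl-1-[(2E,4R,5S)-4-methyl-5-(triethylsilyloxy)hept-2-en-2-yl]cyclohexa-2,4-dien-1-yl methyl carbonate | CC[C@H](O[Si](CC)(CC)CC)[C@H](C)/C=C(\C)[C@]1(OC(=O)OC)C(C)=CC(C)=C[C@@]1(C)c1oc(OC)c(C)c(=O)c1C | intermediate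
28 | triethyl{[(3S,4R,5E)-6-[(1S,6R)-6-(6-methoxy-3,5-dimethyl-4-oxo-4H-pyran-2-yl)-2,4,6-trimethylcyclohexa-2,4-dien-1-yl]-4-methylhept-5-en-3-yl]oxy}silane | CC[C@H](O[Si](CC)(CC)CC)[C@H](C)/C=C(\C)[C@H]1C(C)=CC(C)=C[C@@]1(C)c1oc(OC)c(C)c(=O)c1C | intermediate
29 | (3S,4R,5E)-6-[(1S,6R)-6-(6-methoxy-3,5-dimethyl-4-oxo-4H-pyran-2-yl)-2,4,6-trimethylcyclohexa-2,4-dien-1-yl]-4-methylhept-5-en-3-ol | CC[C@H](O)[C@H](C)/C=C(\C)[C@H]1C(C)=CC(C)=C[C@@]1(C)c1oc(OC)c(C)c(=O)c1C | intermediate
30 | (4R,5E)-6-[(1S,6R)-6-(6-methoxy-3,5-dimethyl-4-oxo-4H-pyran-2-yl)-2,4,6-trimethylcyclohexa-2,4-dien-1-yl]-4-methylhept-5-en-3-one | CCC(=O)[C@H](C)/C=C(\C)[C@H]1C(C)=CC(C)=C[C@@]1(C)c1oc(OC)c(C)c(=O)c1C | target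

Total step count: 15. Longest linear sequence: 10 steps (steps 1–6, then 12–15); the side-chain branch (steps 7–11) joins at step 12.

Steps most likely to fail

1. Step 6 (Proposed new method). The electron-poor, hindered pyronyl ligand may not transfer (acetoxylation of the phenol or C–O reductive elimination at lead could win), or the amine may not differentiate the two ring faces. Fallback (known chemistry, no lead): the ring is built by thermal 6π-electrocyclisation of a tetraenyl pyrone, a known reaction type for such polyenes. It sets out from dianion 3 and vinyl iodide 23 and returns at 28.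
   - Pyrone half: dianion 3 would be acylated with N-propanoylimidazole to methyl 2,4-dimethyl-3,5-dioxoheptanoate F1, cyclised with DBU to 6-ethyl-4-hydroxy-3,5-dimethyl-2H-pyran-2-one F2 and O-methylated with MeOTf to 2-ethyl-6-methoxy-3,5-dimethyl-4H-pyran-4-one F3.
   - Polyene half: Stille coupling of 23 with (E)-2-methyl-3-(tributylstannyl)prop-2-en-1-ol would give (2E,4E,6R,7S)-2,4,6-trimethyl-7-(triethylsilyloxy)nona-2,4-dien-1-ol F4. MnO2 would give (2E,4E,6R,7S)-2,4,6-trimethyl-7-(triethylsilyloxy)nona-2,4-dienal F5. Wittig reaction with 2-(triphenylphosphoranylidene)propanal would give (2E,4E,6E,8R,9S)-2,4,6,8-tetramethyl-9-(triethylsilyloxy)undeca-2,4,6-trienal F6.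
   - Union: the lithium anion of F3 (LiHMDS, at the ethyl CH2) would add to F6 to give 2-[(4E,6E,8E,10R,11S)-3-hydroxy-4,6,8,10-tetramethyl-11-(triethylsilyloxy)trideca-4,6,8-trien-2-yl]-6-methoxy-3,5-dimethyl-4H-pyran-4-one F7 (epimer mixture). Mesylation and DBU elimination would give the all-E tetraene 2-methoxy-3,5-dimethyl-6-[(2E,4E,6E,8E,10R,11S)-4,6,8,10-tetramethyl-11-(triethylsilyloxy)trideca-2,4,6,8-tetraen-2-yl]-4H-pyran-4-one F8.
   - Ring closure: PdCl2(MeCN)2-mediated E→Z isomerisation of the C3=C4 alkene and warming should let the (E,Z,E)-triene close in the thermal disrotatory mode, which places pyrone and side chain cis. The remote side-chain stereocentres give no control over the ring, so 28 would form together with its (1R,6S)-ring diastereomer triethyl{[(3S,4R,5E)-6-[(1R,6S)-6-(6-methoxy-3,5-dimethyl-4-oxo-4H-pyran-2-yl)-2,4,6-trimethylcyclohexa-2,4-dien-1-yl]-4-methylhept-5-en-3-yl]oxy}silane F9 and be separated by HPLC.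

2. Step 5. Ipso-substitution of tin at the electron-poor vinylogous-ester carbon may be slow, and the lead(IV) product may decompose by C–OAc reductive elimination before use. Fallback: boron–lead exchange, which goes through acetate-assisted boron-to-lead transfer, not electrophilic cleavage of C–Sn. It sets out from magnesium reagent 8 and returns at 10. Quenching 8 with B(OMe)3 and mild acid hydrolysis would give (6-methoxy-3,5-dimethyl-4-oxo-4H-pyran-2-yl)boronic acid F10, which with Pb(OAc)4 and catalytic Hg(OAc)2 in CHCl3 should give 10 for immediate use.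

3. Step 13. Hydride may be delivered to another terminus of the extended allyl system (C3, C5 or the side-chain CH), or the allylpalladium may lose facial integrity. Fallback: allyl-metal chemistry at C1 is given up, and the C1–H bond is made together with the C1–C6 bond by the electrocyclisation sequence written under step 6. It sets out from 3 and 23 and returns at 28, with C1 carrying its hydrogen from the start; it makes no compound beyond F1–F9.

Further compounds
F1 | step 6 | methyl 2,4-dimethyl-3,5-dioxoheptanoate | CCC(=O)C(C)C(=O)C(C)C(=O)OC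
F2 | step 6 | 6-ethyl-4-hydroxy-3,5-dimethyl-2H-pyran-2-one | CCC1=C(C)C(O)=C(C)C(=O)O1
F3 | step 6 | 2-ethyl-6-methoxy-3,5-dimethyl-4H-pyran-4-one | CCc1oc(OC)c(C)c(=O)c1C
F4 | step 6 | (2E,4E,6R,7S)-2,4,6-trimethyl-7-(triethylsilyloxy)nona-2,4-dien-1-ol | CC[C@H](O[Si](CC)(CC)CC)[C@H](C)/C=C(\C)/C=C(\C)CO
F5 | step 6 | (2E,4E,6R,7S)-2,4,6-trimethyl-7-(triethylsilyloxy)nona-2,4-dienal | CC[C@H](O[Si](CC)(CC)CC)[C@H](C)/C=C(\C)/C=C(\C)C=O
F6 | step 6 | (2E,4E,6E,8R,9S)-2,4,6,8-tetramethyl-9-(triethylsilyloxy)undeca-2,4,6-trienal | CC[C@H](O[Si](CC)(CC)CC)[C@H](C)/C=C(\C)/C=C(\C)/C=C(\C)C=O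
F7 | step 6 | 2-[(4E,6E,8E,10R,11S)-3-hydroxy-4,6,8,10-tetramethyl-11-(triethylsilyloxy)trideca-4,6,8-trien-2-yl]-6-methoxy-3,5-dimethyl-4H-pyran-4-one (epimers at C2, C3 of the chain) | COc1oc(C(C)C(O)/C(C)=C/C(C)=C/C(C)=C/[C@@H](C)[C@H](CC)O[Si](CC)(CC)CC)c(C)c(=O)c1C
F8 | step 6 | 2-methoxy-3,5-dimethyl-6-[(2E,4E,6E,8E,10R,11S)-4,6,8,10-tetramethyl-11-(triethylsilyloxy)trideca-2,4,6,8-tetraen-2-yl]-4H-pyran-4-one | COc1oc(/C(C)=C/C(C)=C/C(C)=C/C(C)=C/[C@@H](C)[C@H](CC)O[Si](CC)(CC)CC)c(C)c(=O)c1C
F9 | step 6 | triethyl{[(3S,4R,5E)-6-[(1R,6S)-6-(6-methoxy-3,5-dimethyl-4-oxo-4H-pyran-2-yl)-2,4,6-trimethylcyclohexa-2,4-dien-1-yl]-4-methylhept-5-en-3-yl]oxy}silane | CC[C@H](O[Si](CC)(CC)CC)[C@H](C)/C=C(\C)[C@@H]1C(C)=CC(C)=C[C@]1(C)c1oc(OC)c(C)c(=O)c1C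
F10 | step 5 | (6-methoxy-3,5-dimethyl-4-oxo-4H-pyran-2-yl)boronic acid | COc1oc(B(O)O)c(C)c(=O)c1C
F0 | step 13 | none | none
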